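**Assumptions.** Xanthogalenol is achiral: it has no stereocentres, and the only stereo-element is the E-enone, so "single enantiomer" is moot. The commercially available 2',6'-dihydroxy-4'-methoxyacetophenone is taken as the starting material. It is C_s-symmetric, so the two ring positions ortho to OMe are equivalent and mono-C-prenylation has no regiochemical problem.

## Retrosynthetic overview
1. Target ⇒ remove three MOM groups from tri-MOM chalcone 9.
2. 9 ⇒ Claisen–Schmidt condensation of bis-MOM prenyl-acetophenone 6 with 4-(MOMO)benzaldehyde 8. This sets the E-enone.
3. 6 ⇒ bis-MOM protection of 4, which comes from the **proposed new boron-templated ortho-C-prenylation** of symmetric acetophenone 1 with prenol. This desymmetrises 1 and forms the aryl–prenyl C–C bond.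
4. No rings are built. Both aromatic rings come from commercial materials, and there are no stereocentres to set.

## Route

**Step 1**
Reactants: 1 (2',6'-dihydroxy-4'-methoxyacetophenone); 2 (prenol, 3-methylbut-2-en-1-ol); 3 (phenylboronic acid, template and catalyst)
Product: 4, 1-(2,6-dihydroxy-4-methoxy-3-(3-methylbut-2-en-1-yl)phenyl)ethan-1-one
Conditions: 1 (1.5 equiv), 2 (1.0 equiv), PhB(OH)2 (0.5 equiv), 4 Å MS, toluene, 80 °C, 16 h
Reagents that add atoms: prenol, CC(C)=CCO
Why: Proposed new method: the phenol condenses with PhB(OH)2 and prenol to give an ArO–B(Ph)–OCH2CH=CMe2 mixed borinate. The ortho carbon C3' attacks the primary allylic CH2 through a six-membered cyclic, SN2-like transition state in which the B–O oxygen is the leaving group. This should give linear prenyl rather than reverse-prenyl, chromane, or O-prenyl products, and the free-phenol acetophenone carries no protecting groups. Loss of the C3'–H proton regenerates ArO–B(Ph)OH, which exchanges with more prenol (turnover). The closest known chemistry is phenoxyboron-directed ortho-hydroxyalkylation of phenols and boronic-acid-catalysed Friedel–Crafts allylation with allylic alcohols. Using excess 1 limits bis-prenylation, and no stereocentre is involved.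

**Step 2**
Reactants: 4; 5 (chloromethyl methyl ether, MOMCl)
Product: 6, 1-(2,6-bis(methoxymethoxy)-4-methoxy-3-prenylphenyl)ethan-1-one
Conditions: NaH (2.6 equiv), then MOMCl (3.0 equiv), THF/DMF (4:1), 0 °C → rt, 4 h
Reagents that add atoms: MOMCl, COCCl
Why: Williamson-type O-alkylation of the two chelated phenoxides gives the acetals. Protection prevents phenolate deactivation in the next base-mediated condensation and avoids acid-promoted chromane formation. The prenyl alkene and the aryl ketone are untouched.

**Step 3**
Reactants: 7 (4-hydroxybenzaldehyde); 5 (MOMCl)
Product: 8, 4-(methoxymethoxy)benzaldehyde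
Conditions: MOMCl (1.3 equiv), DIPEA (2 equiv), CH2Cl2, 0 °C → rt, 6 h
Reagents that add atoms: MOMCl, COCCl
Why: Standard MOM protection of a phenol. The aldehyde is unaffected.

**Step 4**
Reactants: 6; 8
Product: 9, (E)-1-[2,6-bis(methoxymethoxy)-4-methoxy-3-prenylphenyl]-3-[4-(methoxymethoxy)phenyl]prop-2-en-1-one
Conditions: KOH (3 equiv), EtOH, 0 °C → rt, 24 h
Reagents that add atoms: none
Why: Base-mediated Claisen–Schmidt (aldol) condensation. Dehydration of the β-hydroxy ketone under thermodynamic control gives only the trans (E) enone, matching the target's /C=C/ geometry. The MOM acetals are base-stable, and the aryl ketone has no α-branching to cause epimerisation.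

**Step 5**
Reactants: 9
Product: 10, xanthogalenol, (E)-1-(2,6-dihydroxy-4-methoxy-3-prenylphenyl)-3-(4-hydroxyphenyl)prop-2-en-1-one
Conditions: Amberlyst-15 (H⁺ form), MeOH, 45 °C, 6–10 h (monitor by TLC)
Reagents that add atoms: none
Why: Acid-catalysed transacetalisation of the MOM groups in methanol releases the three phenols as CH2(OMe)2. The mild, heterogeneous acid and moderate temperature should avoid cyclisation of the 2'-OH onto the enone (flavanone) or onto the prenyl alkene (chromane). The E-enone and the prenyl C=C are retained.

## Compound list
1 | 2',6'-dihydroxy-4'-methoxyacetophenone | CC(=O)c1c(O)cc(OC)cc1O | starting material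
2 | prenol (3-methylbut-2-en-1-ol) | CC(C)=CCO | starting material
3 | phenylboronic acid | OB(O)c1ccccc1 | starting material (template/catalyst)
4 | 1-(2,6-dihydroxy-4-methoxy-3-prenylphenyl)ethanone | CC(=O)c1c(O)c(CC=C(C)C)c(OC)cc1O | intermediate
5 | chloromethyl methyl ether (MOMCl) | COCCl | starting material
6 | bis-MOM prenyl acetophenone | CC(=O)c1c(OCOC)c(CC=C(C)C)c(OC)cc1OCOC | intermediate
7 | 4-hydroxybenzaldehyde | O=Cc1ccc(O)cc1 | starting material
8 | 4-(methoxymethoxy)benzaldehyde | COCOc1ccc(C=O)cc1 | intermediate
9 | tri-MOM (E)-chalcone | COCOc1ccc(/C=C/C(=O)c2c(OCOC)cc(OC)c(CC=C(C)C)c2OCOC)cc1 | intermediate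
10 | xanthogalenol | COc1cc(O)c(C(=O)/C=C/c2ccc(O)cc2)c(O)c1CC=C(C)C | target

## Totals
Total steps: 5 (4 on the main branch plus 1 for the aldehyde branch).
Longest linear sequence: 4 steps (1 → 4 → 6 → 9 → 10).

## Three steps most likely to fail
1. **Step 1 (proposed new boron-templated prenylation).** Risks are low conversion (the acetyl C=O chelates boron and blocks the template), bis-prenylation, and chromane formation.
   - Fallback, using known chemistry: C-alkylation of the phenoxide in water. Treat 1 with prenyl bromide (1.1 equiv) and aq. KOH (3 equiv) in H2O/MeOH at 0 °C → rt. Separate mono-prenyl 4 from the bis-prenyl product by chromatography and continue with Step 2.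
2. **Step 5 (MOM removal).** Acid may cyclise the product to a flavanone or chromane.
   - Fallback, bypassing protecting groups: run Claisen–Schmidt condensation directly on free-phenol 4 with 7, using KOH (6 equiv) in EtOH/H2O at 0 °C → rt for several days. This skips Steps 2, 3 and 5.
3. **Step 4 (Claisen–Schmidt on the hindered, di-ortho-substituted bis-MOM ketone).** Conversion may be sluggish.
   - Fallback, a different mechanism: form the lithium enolate of 6 with LDA at –78 °C in THF, add aldehyde 8 for a kinetic aldol, then dehydrate the β-hydroxy ketone with MsCl/Et3N followed by DBU to give the E-enone 9.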